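**Assumption:** the target (C27H40O4) has no stereocentres and is achiral, so "single enantiomer" has no consequence and no stereocontrol is needed. The route is a design from standard reactions and has not been run.

## Retrosynthetic overview

1. No ring is formed: both benzene rings are bought as 3,5-dioxygenated aryl bromides.
2. The three free phenols are carried as benzyl ethers and the C14 chain as a diaryl diyne, so one final H2/Pd-C step saturates both alkynes and removes all three benzyl groups while the aryl methyl ether survives.
3. Disconnect both Ar–C(sp) bonds (two sequential Sonogashira couplings) to tetradeca-1,13-diyne plus two different aryl bromides.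
4. Tetradeca-1,13-diyne comes from 1,10-dibromodecane and lithium acetylide (C10 + 2 × C2 = C14).
5. The unsymmetrical end comes from O-benzylation of 3-bromo-5-methoxyphenol.

## Route

**Step 1**
Reactants: 1, 1,10-dibromodecane; 2, lithium acetylide–ethylenediamine complex
Product: 3, tetradeca-1,13-diyne
Conditions: LiC≡CH·EDA (3 equiv), DMSO, 10 °C → rt, 4 h
Reagents that add atoms: lithium acetylide–ethylenediamine complex, [Li]C#C.NCCN (supplies both C≡CH units)
Why: Double SN2 alkylation of acetylide on an unhindered primary dibromide in DMSO; keeping the temperature at or below rt avoids alkyne isomerisation.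

**Step 2**
Reactants: 4, 3-bromo-5-methoxyphenol; 5, benzyl bromide
Product: 6, 1-(benzyloxy)-3-bromo-5-methoxybenzene
Conditions: BnBr (1.1 equiv), K2CO3, DMF, rt
Reagents that add atoms: benzyl bromide, BrCc1ccccc1
Why: Williamson ether synthesis on the only acidic OH; the aryl bromide and methyl ether are inert.

**Step 3**
Reactants: 7, 1,3-bis(benzyloxy)-5-bromobenzene (1 equiv); 3, tetradeca-1,13-diyne (4 equiv)
Product: 8, 1,3-bis(benzyloxy)-5-(tetradeca-1,13-diyn-1-yl)benzene (Ar–C≡C–(CH2)10–C≡CH)
Conditions: PdCl2(PPh3)2 (3 mol%), CuI (3 mol%), Et3N/DMF, 80 °C, rigorously degassed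
Reagents that add atoms: none (all heavy atoms come from 7 and 3)
Why: Sonogashira coupling; the meta-alkoxy aryl bromide undergoes oxidative addition readily, and the large excess of diyne (recovered by chromatography in hexane) biases towards mono-arylation.

**Step 4**
Reactants: 8, 1,3-bis(benzyloxy)-5-(tetradeca-1,13-diyn-1-yl)benzene; 6, 1-(benzyloxy)-3-bromo-5-methoxybenzene (1.3 equiv)
Product: 9, 1-(benzyloxy)-3-{14-[3,5-bis(benzyloxy)phenyl]tetradeca-1,13-diyn-1-yl}-5-methoxybenzene
Conditions: PdCl2(PPh3)2 (5 mol%), CuI (5 mol%), Et3N/DMF, 80 °C, degassed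
Reagents that add atoms: none (all heavy atoms come from 8 and 6)
Why: Second Sonogashira coupling on the remaining terminal alkyne; the internal aryl alkyne and the benzyl ethers are inert.

**Step 5**
Reactants: 9, the diaryl diyne tris(benzyl ether)
Product: 10, 5-[14-(3-hydroxy-5-methoxyphenyl)tetradecyl]benzene-1,3-diol (target, CID16109872)
Conditions: H2 (1–3 atm), 10% Pd/C, EtOAc/MeOH 1:1, rt, 16 h
Reagents that add atoms: none (H2 adds hydrogen only)
Why: Catalytic hydrogenation saturates both alkynes to CH2CH2 and hydrogenolyses the three benzyl ethers in one pot; the aryl methyl ether and the arenes are untouched under these conditions.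

Check: the chain is 2 + 10 + 2 = 14 CH2 after reduction; one ring carries OH/OMe and the other OH/OH, both 1,3,5-substituted, matching the target SMILES.

## Compound list

1 | 1,10-dibromodecane | BrCCCCCCCCCCBr | starting material
2 | lithium acetylide–ethylenediamine complex | [Li]C#C.NCCN | starting material
3 | tetradeca-1,13-diyne | C#CCCCCCCCCCCC#C | intermediate
4 | 3-bromo-5-methoxyphenol | COc1cc(O)cc(Br)c1 | starting material
5 | benzyl bromide | BrCc1ccccc1 | starting material
6 | 1-(benzyloxy)-3-bromo-5-methoxybenzene | COc1cc(Br)cc(OCc2ccccc2)c1 | intermediate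
7 | 1,3-bis(benzyloxy)-5-bromobenzene | Brc1cc(OCc2ccccc2)cc(OCc2ccccc2)c1 | starting material
8 | 1,3-bis(benzyloxy)-5-(tetradeca-1,13-diyn-1-yl)benzene | C#CCCCCCCCCCCC#Cc1cc(OCc2ccccc2)cc(OCc2ccccc2)c1 | intermediate
9 | 1-(benzyloxy)-3-{14-[3,5-bis(benzyloxy)phenyl]tetradeca-1,13-diyn-1-yl}-5-methoxybenzene | COc1cc(OCc2ccccc2)cc(C#CCCCCCCCCCCC#Cc2cc(OCc3ccccc3)cc(OCc3ccccc3)c2)c1 | intermediate
10 | 5-[14-(3-hydroxy-5-methoxyphenyl)tetradecyl]benzene-1,3-diol | COc1cc(O)cc(CCCCCCCCCCCCCCc2cc(O)cc(O)c2)c1 | target

## Summary

**Total steps:** 5. If diyne 3 is bought from a specialty supplier, this drops to 4.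

**Longest linear sequence:** 4 steps (1 → 3 → 8 → 9 → 10).

**Steps most likely to fail, with fallbacks:**

1. **Step 3 (mono-Sonogashira on a symmetric diyne).** Risks are bis-arylation and Glaser homocoupling. Fallback: a non-statistical Wittig sequence. React 3,5-bis(benzyloxy)benzaldehyde with the ylide of (12-hydroxydodecyl)triphenylphosphonium bromide, oxidise the alcohol to the aldehyde, run a second Wittig with (3-benzyloxy-5-methoxybenzyl)triphenylphosphonium bromide, and finish with the same H2/Pd-C step.

2. **Step 4 (second Sonogashira on the valuable alkyne 8).** Risks are a sluggish coupling and homodimerisation of 8. Fallback: form the bond by sp–sp3 acetylide alkylation instead. Make 3-benzyloxy-5-methoxyphenylacetylene (Ohira–Bestmann on the aldehyde), lithiate it, and alkylate an Ar–C≡C–(CH2)10–Br partner in THF/DMPU.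

3. **Step 1 (double acetylide alkylation).** Risks are mono-alkylation, E2 elimination and alkyne migration. Fallback: drop the diyne and use commercial tetradeca-1,13-diene. Hydroborate with 9-BBN and run sequential B-alkyl Suzuki–Miyaura couplings with 7 and then 6 (PdCl2(dppf), K3PO4). This gives the saturated C14 chain directly, leaving only hydrogenolytic debenzylation.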